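Its constants are made up, and the outcome is calculated.

- Keep your books on X rather than on the clock: each J that reaches J.X spends one X, and each J.X that goes on to X.J.X or G spends one more.

    Z ⇌ J.X, rate k1*(cs1 - [J.X]) while solid is left; crystals form when [J.X] > cs1 (cs1 = 12 mM, k1 = 4.9 min⁻¹)
    X + J.X → G (k2 = 1.1 M⁻¹ min⁻¹)
    J + X → J.X (k3 = 19 M⁻¹ min⁻¹)
    X + J.X → X.J.X (k4 = 5.9 M⁻¹ min⁻¹)

J 29 mM; X 43.5 mM (fed, over 4.0 min); time 2.0 h

- J.X is meant together with its Z
- solid, in amounts per volume of the solution: Z
- the reaction counts as stopped when no species that holds the J changes by six tenths of a point or more over the second half of the time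
- run time (flask): 2.0 h

- the state of affairs at 2.0 h: stopped, and by what, or still going (all of J has reacted / forward and back rates have come level / it is still moving / X has run out first)
- part of the J gone at 2.0 h
- the J.X standing at 2.0 h, as a percentage of the J charged
- the X.J.X standing at 2.0 h, as a percentage of the J charged

- Count in fractions of the J charge, so that the surplus of X, the X charged beyond one equivalent of J, is 0.500. Once X is gone, the part gone onward equals the surplus plus the J left.
- One extreme: X finishes J first, so no J is left, J.X holds 50.0% and the onward part is the surplus. The other extreme: each J takes two X at once, so X.J.X could reach 75.0% and 25.0% of the J is left.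
- With solid present, dissolved J.X stands near 41.4%, less than the 50.0% of the first extreme. At the full J charge, X then goes to J 6.56 times faster than to J.X, so this flask lies near the first extreme.
- I treat the J left as a correction: if dissolved J.X stood at its solubility throughout, it would be exp(-6.56 × onward part), which gives 3.76%, then 2.94% on a second pass.
- With dissolved J.X held near its solubility, X, the limiting reagent, then decays pseudo-first-order with an estimated half-life of 8.25 min, much shorter than the time. With 84.3% of the onward part going to X.J.X, I commit to a stop for lack of X, with 97.1% of J gone, J.X 44.1% and X.J.X 44.6%.
- The forecast names the same stop, X has run out first, and differs slightly from my figures, with 97.5% gone, J.X 45% and X.J.X 44%, holding that “J.X sits at its 12 mM solubility for nearly the whole run”.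

The simulation gives the outcome "X has run out first", with 97.5% of the J gone, J.X at 45.0% and X.J.X at 44.3%, as forecast. In this flask X stands at 0% of its charge after 2.00 h, and no share moves by more than 0.11 percentage points over the second half of the time. Adding the J left, 2.5%, to the surplus gives an onward part of 52.5%, of which the split gives X.J.X 44.3%.

- In the neighbour flask with 74 mM of X, the surplus is 1.55, more than one, so each J can go onward: expect X.J.X 84.3% and X 21.6% of its charge left. The computed flask holds X.J.X 84.3%, G 15.7% and X 21.6%.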